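**Retrosynthetic overview**

1. The target is reached from its bis-MOM/TBS-protected form by one acidic methanolysis; no other functional group change is needed at the end.
2. The protected skeleton is cut at C7′–C8′ (side chain numbered from the ring-bound carbon C1′ to the methyl C17′) by a Zweifel olefination of a primary alkyl pinacolboronate with an (E)-alkenyllithium, which forms this bond and the cis C8′=C9′ alkene together. The enabling feature is the isolated 1,2-disubstituted C8′=C9′ double bond: C8′ carries one hydrogen and sits next to the unbranched methylene C7′, so C8′ can be the boron-bound carbon of an (E)-alkenylboronate and C7′ a primary migrating group, with the resorcinol ring and the C16′ carbinol seven carbons away on either side.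
3. The alkylboronate comes from iridium-catalysed hydroboration of a terminal alkene, itself made by B-alkyl Suzuki–Miyaura coupling of bis-MOM-protected 5-bromoresorcinol with hepta-1,6-diene.
4. The (E)-alkenyl iodide comes from hydrozirconation–iodination of TBS-protected (S)-dec-9-yn-2-ol, made by alkyne zipper isomerisation of (S)-dec-4-yn-2-ol from (S)-propylene oxide and hept-1-yne; the C16′ stereocentre is bought.
5. No ring is formed: the resorcinol ring is carried intact from 5-bromoresorcinol.

Key step: step 8

Remark: CIP analysis of the SMILES gives (S) at the C16′ carbinol and Z at C8′=C9′, so (S)-propylene oxide of high enantiomeric purity is taken as the source of the stereocentre.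

**Step 1**
Reactants: 1 5-bromobenzene-1,3-diol (5-bromoresorcinol)
Product: 2 1-bromo-3,5-bis(methoxymethoxy)benzene
Conditions: NaH (2.4 equiv), THF/DMF, 0 °C; MOMCl (2.4 equiv), 0 °C → rt
Reagents that add atoms: chloromethyl methyl ether (MOMCl), COCCl
Why: Williamson-type O-alkylation of both phenoxides by the reactive α-chloro ether should give the bis-acetal, which is inert to the bases, boranes and organometallics used later and is removed by dilute acid.

**Step 2**
Reactants: 2 1-bromo-3,5-bis(methoxymethoxy)benzene; 3 hepta-1,6-diene
Product: 5 1-(hept-6-en-1-yl)-3,5-bis(methoxymethoxy)benzene, via alkylborane 4 (not isolated)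
Conditions: 3 (4 equiv), 9-BBN (1.2 equiv), THF, 0 °C → rt, excess 3 removed in vacuo; then 2 (1.0 equiv), PdCl2(dppf) (3 mol %), 3 M aq NaOH, THF, 65 °C
Reagents that add atoms: none
Why: Anti-Markovnikov hydroboration of one terminal alkene of the excess diene by 9-BBN, then B-alkyl Suzuki–Miyaura coupling in which hydroxide-activated transfer of the primary alkyl group to the arylpalladium bromide outruns β-hydride elimination with the wide-bite-angle dppf ligand, should give the arylheptene with the second alkene untouched.

**Step 3**
Reactants: 5 1-(hept-6-en-1-yl)-3,5-bis(methoxymethoxy)benzene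
Product: 6 2-{7-[3,5-bis(methoxymethoxy)phenyl]heptyl}-4,4,5,5-tetramethyl-1,3,2-dioxaborolane
Conditions: HBpin (1.2 equiv), [Ir(cod)Cl]2 (1.5 mol %), dppm (3 mol %), CH2Cl2, rt
Reagents that add atoms: pinacolborane (HBpin), [H]B1OC(C)(C)C(C)(C)O1
Why: Iridium-catalysed hydroboration of a terminal alkene with pinacolborane should place boron on the terminal carbon with high linear selectivity and tolerates acetals and electron-rich arenes.

**Step 4**
Reactants: 7 hept-1-yne; 8 (S)-2-methyloxirane ((S)-propylene oxide)
Product: 10 (S)-dec-4-yn-2-ol, via lithium acetylide 9 (not isolated)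
Conditions: 7 (1.3 equiv), n-BuLi (1.3 equiv), THF, −78 °C; BF3·OEt2 (1.3 equiv), −78 °C; then 8 (1.0 equiv), −78 °C; H2O quench
Reagents that add atoms: none
Why: BF3-promoted opening of a terminal epoxide by a lithium acetylide (Yamaguchi–Hirao alkynylation) is an SN2 attack at the unsubstituted carbon, so the stereocentre of (S)-propylene oxide is not touched and becomes the (S)-carbinol.

**Step 5**
Reactants: 10 (S)-dec-4-yn-2-ol
Product: 11 (S)-dec-9-yn-2-ol
Conditions: KH (5 equiv), H2N(CH2)3NH2 (forms KNH(CH2)3NH2), 0 °C → rt; H2O quench
Reagents that add atoms: none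
Why: Alkyne zipper isomerisation moves the triple bond through propargyl/allenyl anions to the chain end remote from the alkoxide, where irreversible deprotonation of the terminal alkyne C–H holds it; the carbinol C–H is not acidic, so the stereocentre should be retained.

**Step 6**
Reactants: 11 (S)-dec-9-yn-2-ol
Product: 12 (S)-tert-butyl(dec-9-yn-2-yloxy)dimethylsilane
Conditions: TBSCl (1.2 equiv), imidazole (2.5 equiv), DMF, rt
Reagents that add atoms: tert-butyldimethylsilyl chloride (TBSCl), CC(C)(C)[Si](C)(C)Cl
Why: Imidazole-mediated silylation of the secondary alcohol should give a TBS ether that withstands Cp2Zr(H)Cl, t-BuLi at −78 °C and NaOMe and is cleaved in the final acid step.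

**Step 7**
Reactants: 12 (S)-tert-butyl(dec-9-yn-2-yloxy)dimethylsilane
Product: 14 (S,E)-tert-butyl[(10-iododec-9-en-2-yl)oxy]dimethylsilane, via alkenylzirconocene chloride 13 (not isolated)
Conditions: Cp2Zr(H)Cl (1.3 equiv), THF, rt, dark; then I2 (1.3 equiv), 0 °C
Reagents that add atoms: iodine (I2), II
Why: Schwartz hydrozirconation adds Zr–H syn across the terminal alkyne with zirconium on the terminal carbon, and iododezirconation with retention should give the (E)-1-iodoalkene.

**Step 8**
Reactants: 14 (S,E)-tert-butyl[(10-iododec-9-en-2-yl)oxy]dimethylsilane; 6 2-{7-[3,5-bis(methoxymethoxy)phenyl]heptyl}-4,4,5,5-tetramethyl-1,3,2-dioxaborolane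
Product: 18 (S,Z)-tert-butyl({17-[3,5-bis(methoxymethoxy)phenyl]heptadec-9-en-2-yl}oxy)dimethylsilane, via alkenyllithium 15 (not isolated), via lithium boronate complex 16 (not isolated), via iodoalkylboronic ester 17 (not isolated)
Conditions: 14 (1.2 equiv), t-BuLi (2.4 equiv), Et2O, −78 °C; 6 (1.0 equiv) in THF, −78 °C; I2 (1.3 equiv) in MeOH, −78 °C; NaOMe (3 equiv) in MeOH, −78 °C → rt; aq Na2S2O3
Reagents that add atoms: none
Why: Lithium–iodine exchange converts 14 with retention into (E)-alkenyllithium 15, which adds to the empty boron orbital of 6 to give boronate 16; iodine then forms an iodonium ion on the alkenyl π-bond, the primary C7′ alkyl group migrates from boron to C8′ anti to the opening C–I bond to give β-iodoalkylboronic ester 17, and methoxide attack at boron triggers anti-periplanar loss of boron and iodide. This is the Zweifel olefination in its boronic-ester form, a transition-metal-free oxidative union of two carbon nucleophiles (an alkylboron carbon and an alkenyllithium carbon) with iodine as the oxidant. No ring is closed and no lasting stereocentre is made: the two transient stereocentres of 17 arise by stereospecific anti addition, so the diastereomers from attack on either alkene face collapse by anti elimination to the same alkene. The element that controls the new double-bond geometry is therefore the E geometry of 14, fixed by the syn hydrozirconation, which the anti-addition/anti-elimination pair should invert cleanly to Z. The step needs Z over E selectivity, migration of carbon and not oxygen, and boronate formation in preference to proton transfer; these are secured by the stereospecific mechanism, by the pinacol oxygens being non-migrating ligands so that the unhindered primary chain is the only group able to shift, and by the absence of acidic hydrogens, since every hydroxyl is masked as a MOM or TBS ether and the arene never meets t-BuLi. The C16′ stereocentre is remote from the reacting atoms and should be unaffected.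

**Step 9**
Reactants: 18 (S,Z)-tert-butyl({17-[3,5-bis(methoxymethoxy)phenyl]heptadec-9-en-2-yl}oxy)dimethylsilane
Product: 19 (S,Z)-5-(16-hydroxyheptadec-8-en-1-yl)benzene-1,3-diol (Hansfordiol E)
Conditions: conc. aq HCl (excess), MeOH, 45 °C
Reagents that add atoms: none
Why: Acid-catalysed methanolysis should cleave both aryl MOM acetals and the secondary TBS ether in one operation under conditions that leave an isolated Z-alkene and a secondary alcohol alone, with the large excess of methanol trapping the methoxymethyl cation before it can alkylate the resorcinol ring.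

**Compound list**

1 | 5-bromobenzene-1,3-diol (5-bromoresorcinol) | Oc1cc(O)cc(Br)c1 | starting material
2 | 1-bromo-3,5-bis(methoxymethoxy)benzene | COCOc1cc(Br)cc(OCOC)c1 | intermediate
3 | hepta-1,6-diene | C=CCCCC=C | starting material
4 | 9-(hept-6-en-1-yl)-9-borabicyclo[3.3.1]nonane | C=CCCCCCB1C2CCCC1CCC2 | intermediate (not isolated)
5 | 1-(hept-6-en-1-yl)-3,5-bis(methoxymethoxy)benzene | C=CCCCCCc1cc(OCOC)cc(OCOC)c1 | intermediate
6 | 2-{7-[3,5-bis(methoxymethoxy)phenyl]heptyl}-4,4,5,5-tetramethyl-1,3,2-dioxaborolane | COCOc1cc(CCCCCCCB2OC(C)(C)C(C)(C)O2)cc(OCOC)c1 | intermediate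
7 | hept-1-yne | C#CCCCCC | starting material
8 | (S)-2-methyloxirane ((S)-propylene oxide) | C[C@H]1CO1 | starting material
9 | hept-1-yn-1-yllithium | [Li]C#CCCCCC | intermediate (not isolated)
10 | (S)-dec-4-yn-2-ol | C[C@H](O)CC#CCCCCC | intermediate
11 | (S)-dec-9-yn-2-ol | C[C@H](O)CCCCCCC#C | intermediate
12 | (S)-tert-butyl(dec-9-yn-2-yloxy)dimethylsilane | C[C@H](O[Si](C)(C)C(C)(C)C)CCCCCCC#C | intermediate
13 | chlorobis(cyclopentadienyl)[(S,E)-9-(tert-butyldimethylsilyloxy)dec-1-en-1-yl]zirconium | C[C@H](O[Si](C)(C)C(C)(C)C)CCCCCC/C=C/[Zr](Cl)(C1C=CC=C1)C1C=CC=C1 | intermediate (not isolated)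
14 | (S,E)-tert-butyl[(10-iododec-9-en-2-yl)oxy]dimethylsilane | C[C@H](O[Si](C)(C)C(C)(C)C)CCCCCC/C=C/I | intermediate
15 | [(S,E)-9-(tert-butyldimethylsilyloxy)dec-1-en-1-yl]lithium | C[C@H](O[Si](C)(C)C(C)(C)C)CCCCCC/C=C/[Li] | intermediate (not isolated)
16 | lithium {7-[3,5-bis(methoxymethoxy)phenyl]heptyl}[(S,E)-9-(tert-butyldimethylsilyloxy)dec-1-en-1-yl](pinacolato)borate | [Li+].C[C@H](O[Si](C)(C)C(C)(C)C)CCCCCC/C=C/[B-]1(CCCCCCCc2cc(OCOC)cc(OCOC)c2)OC(C)(C)C(C)(C)O1 | intermediate (not isolated)
17 | tert-butyl({17-[3,5-bis(methoxymethoxy)phenyl]-9-iodo-10-(4,4,5,5-tetramethyl-1,3,2-dioxaborolan-2-yl)heptadecan-2-yl}oxy)dimethylsilane; (2S,9S,10S) isomer shown, the (2S,9R,10R) isomer from the other alkene face should form alongside and converge | C[C@H](O[Si](C)(C)C(C)(C)C)CCCCCC[C@H](I)[C@@H](B1OC(C)(C)C(C)(C)O1)CCCCCCCc1cc(OCOC)cc(OCOC)c1 | intermediate (not isolated)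
18 | (S,Z)-tert-butyl({17-[3,5-bis(methoxymethoxy)phenyl]heptadec-9-en-2-yl}oxy)dimethylsilane | C[C@H](O[Si](C)(C)C(C)(C)C)CCCCCC/C=C\CCCCCCCc1cc(OCOC)cc(OCOC)c1 | intermediate
19 | (S,Z)-5-(16-hydroxyheptadec-8-en-1-yl)benzene-1,3-diol (Hansfordiol E) | C[C@H](O)CCCCCC/C=C\CCCCCCCc1cc(O)cc(O)c1 | target

**Summary**

Total step count: 9. Longest linear sequence: 6 steps (steps 4 to 9, from hept-1-yne and (S)-propylene oxide).

**Steps most likely to fail**

Step 8. The risks are incomplete boronate formation through adventitious protonation of the alkenyllithium, and erosion of the Z geometry if migration and elimination do not both run anti. The fallback makes the same C7′–C8′ bond as an sp–sp3 bond and sets out from 6, with 12 as partner. Oxidation of 6 (NaBO3·4H2O, THF/H2O) would give 7-[3,5-bis(methoxymethoxy)phenyl]heptan-1-ol F1. I2, PPh3 and imidazole would convert it into 1-(7-iodoheptyl)-3,5-bis(methoxymethoxy)benzene F2. Alkyne 12 would be deprotonated (n-BuLi, THF/DMPU, −78 °C) to [(S)-9-(tert-butyldimethylsilyloxy)dec-1-yn-1-yl]lithium F3 and alkylated with F2 to (S)-tert-butyl({17-[3,5-bis(methoxymethoxy)phenyl]heptadec-9-yn-2-yl}oxy)dimethylsilane F4. Semi-hydrogenation of F4 (H2, Pd/CaCO3 poisoned with Pb(OAc)2, quinoline, hexane) would return to the route at 18.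

Step 2. The risks are double hydroboration of the diene, leading to twofold arylation, and slow alkyl transfer with protodeboronation. The fallback reverses the polarity of the coupling and sets out from 2. Mg turnings with LiCl in THF would convert 2 into [3,5-bis(methoxymethoxy)phenyl]magnesium bromide F5. Coupling of F5 with 7-bromohept-1-ene under Li2CuCl4 catalysis (THF, −20 °C → rt) would come back to the route at 5.

Step 5. The risks are incomplete migration of the triple bond, leaving internal alkyne isomers that are hard to separate, and base-induced decomposition on scale. The fallback avoids the isomerisation, replaces steps 4 and 5, and sets out from 8. Epoxide 8 would be opened under CuI catalysis with (5-chloropentyl)magnesium bromide F6, made from 1-bromo-5-chloropentane and Mg, to give (S)-8-chlorooctan-2-ol F7. Displacement of chloride with LiC≡CH·H2N(CH2)2NH2 (excess, DMSO, rt) would come back to the route at 11.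

**Further compounds**

F1 | step 8 | 7-[3,5-bis(methoxymethoxy)phenyl]heptan-1-ol | OCCCCCCCc1cc(OCOC)cc(OCOC)c1
F2 | step 8 | 1-(7-iodoheptyl)-3,5-bis(methoxymethoxy)benzene | ICCCCCCCc1cc(OCOC)cc(OCOC)c1
F3 | step 8 | [(S)-9-(tert-butyldimethylsilyloxy)dec-1-yn-1-yl]lithium | C[C@H](O[Si](C)(C)C(C)(C)C)CCCCCCC#C[Li]
F4 | step 8 | (S)-tert-butyl({17-[3,5-bis(methoxymethoxy)phenyl]heptadec-9-yn-2-yl}oxy)dimethylsilane | C[C@H](O[Si](C)(C)C(C)(C)C)CCCCCCC#CCCCCCCCc1cc(OCOC)cc(OCOC)c1
F5 | step 2 | [3,5-bis(methoxymethoxy)phenyl]magnesium bromide | COCOc1cc([Mg]Br)cc(OCOC)c1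
F6 | step 5 | (5-chloropentyl)magnesium bromide | ClCCCCC[Mg]Br
F7 | step 5 | (S)-8-chlorooctan-2-ol | C[C@H](O)CCCCCCCl
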